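**Assumptions (one line each)**
- The target has no stereocentres: the quaternary reverse-prenyl carbon carries two identical methyls, and the biaryl axes are treated as non-isolable, as in the given SMILES. No stereocontrol is needed.
- 2,4,5-Trimethoxybenzaldehyde, 7-bromoindole and N-Boc-indol-3-yl-Bpin are commercial.
- Numbered compounds are the substrates and building blocks. Small reagents that add atoms are given by name and SMILES in the reagent line.

## Retrosynthesis
1. Asterriquinol H ← remove the phenol (diethylcarbamate) and indole N-Boc groups ← Suzuki coupling of a hindered Ar–Br with N-Boc-7-prenylindol-3-yl-Bpin (the 7-prenylindole unit is made from 7-bromoindole).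
2. That Ar–Br ← **new step: late-stage C2 reverse-prenylation of a 3-aryl-NH-indole** (3-chloroindolenine / prenyl-9-BBN). This avoids a tetra-ortho Suzuki coupling onto a 2-tert-alkylindole.
3. The 3-aryl indole ← chemoselective Suzuki coupling at the C–I bond of a differentiated Br/I arene. The arene comes from 2,4,5-trimethoxyphenol by carbamate-directed ortho-metalation/bromination, then iodination.
4. No ring is formed in the route: all three rings pre-exist. The bonds are made in this order: arene halogens, aryl–indole A, indole-A C2–C(Me)2CH=CH2, aryl–indole B, deprotection.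

## Route

**Step 1**
Reactants: 1 (2,4,5-trimethoxybenzaldehyde)
Product: 2 (2,4,5-trimethoxyphenol)
Conditions: mCPBA, CH2Cl2, 0 °C→rt; then KOH, MeOH/H2O, rt
Reagents that add atoms: mCPBA, OOC(=O)c1cccc(Cl)c1 (supplies the phenol O)
Why: Dakin-type Baeyer–Villiger oxidation of an electron-rich benzaldehyde gives the aryl formate, and hydrolysis releases the phenol. No stereocentres are involved.

**Step 2**
Reactants: 2
Product: 3 (2,4,5-trimethoxyphenyl N,N-diethylcarbamate)
Conditions: NaH, THF, 0 °C; then ClCONEt2, rt
Reagents that add atoms: N,N-diethylcarbamoyl chloride, CCN(CC)C(=O)Cl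
Why: O-acylation of the phenoxide installs the strongest directed-metalation group, which also serves as the phenol protecting group.

**Step 3**
Reactants: 3
Product: 4 (2-bromo-3,4,6-trimethoxyphenyl N,N-diethylcarbamate)
Conditions: s-BuLi, TMEDA, THF, −78 °C; then BrCCl2CCl2Br, −78 °C→rt
Reagents that add atoms: 1,2-dibromotetrachloroethane, BrC(Cl)(Cl)C(Cl)(Cl)Br
Why: Directed ortho-metalation. The OCb group cooperates with the flanking OMe at C6, which is more acidic than the C3–H between two OMe groups, and the aryllithium is brominated. This sets the Br at the future indole-B site.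

**Step 4**
Reactants: 4
Product: 5 (2-bromo-5-iodo-3,4,6-trimethoxyphenyl N,N-diethylcarbamate)
Conditions: NIS, MeCN, cat. TFA, rt
Reagents that add atoms: N-iodosuccinimide, O=C1CCC(=O)N1I
Why: Electrophilic iodination of the only remaining aromatic C–H, which is flanked by two OMe groups, gives a Br/I-differentiated arene. The iodine sits at the future indole-A site.

**Step 5**
Reactants: 5; 6 (tert-butyl 3-(pinacolboryl)indole-1-carboxylate)
Product: 7 (3-aryl-N-Boc-indole, Br and OCb intact)
Conditions: Pd(dppf)Cl2 (5 mol%), K3PO4, dioxane/H2O, 80 °C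
Reagents that add atoms: 6 (N-Boc-indol-3-yl unit)
Why: Suzuki–Miyaura coupling proceeds at the weaker C–I bond in preference to the C–Br bond, forming a tri-ortho-substituted biaryl with a free indole C2–H.

**Step 6**
Reactants: 7
Product: 8 (3-aryl-1H-indole)
Conditions: NaOMe (0.3 equiv), MeOH/THF, rt
Reagents that add atoms: none
Why: Methoxide-mediated N-deBoc of the indole (the N-acylindole is an active amide) leaves the aryl diethylcarbamate and aryl bromide untouched. The free N–H is needed for the next step.

**Step 7 (new step)**
Reactants: 8; 9 (prenyl-9-BBN, prepared in situ from prenylMgCl and B-methoxy-9-BBN)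
Product: 10 (2-(2-methylbut-3-en-2-yl)-3-aryl-1H-indole)
Conditions: (i) tBuOCl, Et3N, THF, −78 °C; (ii) 9, THF, −78 °C→rt; (iii) 1 M NaOH, rt
Reagents that add atoms: prenyl-9-BBN, CC(C)=CCB1C2CCCC1CCC2 (its γ-carbon becomes the C(Me)2CH=CH2 unit). tBuOCl (CC(C)(C)OCl) only supplies a transient Cl, which is lost.
Why: **Proposed new method:** the 3-aryl indole is chlorinated at C3 to give a 3-aryl-3-chloro-3H-indole. The allylborane adds to the C2=N bond through a chair-like six-membered transition state that delivers the γ-carbon (CMe2), forming the tertiary centre at C2. Loss of HCl then re-aromatises the indole. The closest known reaction is the 3-chloroindolenine/prenyl-9-BBN reverse prenylation of 3-alkylindoles (tryprostatin B type), which has not been applied to a 3-(hexasubstituted tetraalkoxyaryl)indole. The central arene has no C–H to chlorinate, and the 7-prenylindole is attached only afterwards, so its free C2–H and prenyl alkene are not exposed. The step does real work: it builds the hindered C2 quaternary carbon next to the crowded biaryl axis.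

**Step 8**
Reactants: 11 (7-bromoindole)
Product: 12 (7-allylindole)
Conditions: allylSnBu3, Pd(PPh3)4 (5 mol%), toluene, 110 °C
Reagents that add atoms: allyltributylstannane, C=CC[Sn](CCCC)(CCCC)CCCC
Why: Stille allylation of an aryl bromide, linear-selective.

**Step 9**
Reactants: 12
Product: 13 (7-prenylindole)
Conditions: Grubbs II (5 mol%), 2-methyl-2-butene (20 equiv), CH2Cl2, 40 °C, sealed tube
Reagents that add atoms: 2-methyl-2-butene, CC=C(C)C (supplies the =CMe2 terminus; propene is lost)
Why: Olefin cross-metathesis converts the terminal allyl group to the trisubstituted prenyl alkene.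

**Step 10**
Reactants: 13
Product: 14 (3-bromo-7-prenylindole)
Conditions: NBS, THF, −78→0 °C
Reagents that add atoms: N-bromosuccinimide, O=C1CCC(=O)N1Br
Why: Electrophilic bromination occurs at indole C3, which is far more nucleophilic than the prenyl alkene.

**Step 11**
Reactants: 14
Product: 15 (N-Boc-3-bromo-7-prenylindole)
Conditions: Boc2O, DMAP, MeCN, rt
Reagents that add atoms: di-tert-butyl dicarbonate, CC(C)(C)OC(=O)OC(=O)OC(C)(C)C
Why: N-acylation protects the N–H and stabilises the 3-bromoindole for borylation.

**Step 12**
Reactants: 15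
Product: 16 (N-Boc-7-prenylindol-3-yl-Bpin)
Conditions: B2pin2, Pd(dppf)Cl2, KOAc, dioxane, 90 °C
Reagents that add atoms: bis(pinacolato)diboron, CC1(C)OB(OC1(C)C)B2OC(C)(C)C(C)(C)O2
Why: Miyaura borylation of an aryl bromide.

**Step 13**
Reactants: 10; 16
Product: 17 (N-Boc indole-B, OCb and free indole-A NH)
Conditions: XPhos Pd G3 (5 mol%), K3PO4, dioxane/H2O, 100 °C
Reagents that add atoms: 16 (N-Boc-7-prenylindol-3-yl unit)
Why: Suzuki–Miyaura coupling with a bulky biarylphosphine catalyst overcomes the di-ortho-substituted (OCb, OMe), electron-rich aryl bromide; partial thermal N-Boc loss is harmless because step 14 removes the rest.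

**Step 14**
Reactants: 17
Product: 18 (bis-NH indole, aryl carbamate)
Conditions: NaOMe (0.3 equiv), MeOH/THF, rt
Reagents that add atoms: none
Why: Same mild N-deBoc as step 6; the carbamate, alkenes and methyl ethers survive.

**Step 15**
Reactants: 18
Product: 19 (asterriquinol H)
Conditions: LiAlH4 (5 equiv), THF, 65 °C, Ar; Fieser work-up
Reagents that add atoms: none (hydride only adds H)
Why: Hydride attack at the carbamate C=O expels the phenoxide (reductive aryl-carbamate cleavage), leaving the OMe groups, both indoles and both alkenes intact.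

## Checks performed
- **Structure match:** the central arene in 19 runs ArA–C(OMe)–C(OMe)–C(ArB)–C(OH)–C(OMe)–back to ArA. Read the other way round this is ArA, OMe, OH, ArB, OMe, OMe, which equals the target. Indole A is 2-(1,1-dimethylallyl)-3-yl, indole B is 7-prenyl-3-yl, and both are NH.
- **Atom bookkeeping:** each step's product follows from its reactants with all atoms accounted for, and the last product is the target.
- **Functional-group survival:** the 7-prenylindole is introduced only after the tBuOCl step, and the Br/I pair is used in the order I then Br.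
- **Stereochemistry:** there are no stereocentres to set or scramble.

## Compound list
1 | 2,4,5-trimethoxybenzaldehyde | O=Cc1cc(OC)c(OC)cc1OC | starting material
2 | 2,4,5-trimethoxyphenol | Oc1cc(OC)c(OC)cc1OC | intermediate
3 | 2,4,5-trimethoxyphenyl N,N-diethylcarbamate | CCN(CC)C(=O)Oc1cc(OC)c(OC)cc1OC | intermediate
4 | 2-bromo-3,4,6-trimethoxyphenyl N,N-diethylcarbamate | CCN(CC)C(=O)Oc1c(Br)c(OC)c(OC)cc1OC | intermediate
5 | 2-bromo-5-iodo-3,4,6-trimethoxyphenyl N,N-diethylcarbamate | CCN(CC)C(=O)Oc1c(Br)c(OC)c(OC)c(I)c1OC | intermediate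
6 | tert-butyl 3-(pinacolboryl)indole-1-carboxylate | CC1(C)OB(OC1(C)C)c1cn(C(=O)OC(C)(C)C)c2ccccc12 | starting material
7 | N-Boc-3-(aryl)indole (aryl = 4-bromo-2,3,6-trimethoxy-5-OCb) | CCN(CC)C(=O)Oc1c(Br)c(OC)c(OC)c(-c2cn(C(=O)OC(C)(C)C)c3ccccc23)c1OC | intermediate
8 | 3-aryl-1H-indole | CCN(CC)C(=O)Oc1c(Br)c(OC)c(OC)c(-c2c[nH]c3ccccc23)c1OC | intermediate
9 | prenyl-9-BBN | CC(C)=CCB1C2CCCC1CCC2 | starting material (prepared in situ)
10 | 2-(1,1-dimethylallyl)-3-aryl-1H-indole | C=CC(C)(C)c1[nH]c2ccccc2c1-c1c(OC)c(OC)c(Br)c(OC(=O)N(CC)CC)c1OC | intermediate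
11 | 7-bromoindole | Brc1cccc2cc[nH]c12 | starting material
12 | 7-allylindole | C=CCc1cccc2cc[nH]c12 | intermediate
13 | 7-prenylindole | CC(C)=CCc1cccc2cc[nH]c12 | intermediate
14 | 3-bromo-7-prenylindole | CC(C)=CCc1cccc2c(Br)c[nH]c12 | intermediate
15 | N-Boc-3-bromo-7-prenylindole | CC(C)=CCc1cccc2c(Br)cn(C(=O)OC(C)(C)C)c12 | intermediate
16 | N-Boc-7-prenylindol-3-yl-Bpin | CC(C)=CCc1cccc2c(B3OC(C)(C)C(C)(C)O3)cn(C(=O)OC(C)(C)C)c12 | intermediate
17 | coupled N-Boc compound | C=CC(C)(C)c1[nH]c2ccccc2c1-c1c(OC)c(OC)c(-c2cn(C(=O)OC(C)(C)C)c3c(CC=C(C)C)cccc23)c(OC(=O)N(CC)CC)c1OC | intermediate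
18 | bis-NH carbamate | C=CC(C)(C)c1[nH]c2ccccc2c1-c1c(OC)c(OC)c(-c2c[nH]c3c(CC=C(C)C)cccc23)c(OC(=O)N(CC)CC)c1OC | intermediate
19 | asterriquinol H | C=CC(C)(C)c1[nH]c2ccccc2c1-c1c(OC)c(O)c(-c2c[nH]c3c(CC=C(C)C)cccc23)c(OC)c1OC | target

## Totals
- Total steps: 15.
- Longest linear sequence: 10 steps (1→2→3→4→5→6→7→13→14→15). The indole-B branch is 5 steps, joining at step 13.

## Three steps most likely to fail
1. **Step 7 (proposed new step).** The tBuOCl may oxidise the electron-rich tetraalkoxyarene, the 3-aryl-3-chloroindolenine may ionise or undergo a 1,2-aryl shift, or the crowded C2 may be inaccessible to prenyl-9-BBN.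
   - Fallback using known chemistry: make 2-(1,1-dimethylallyl)indole from indole by the standard Danishefsky reverse prenylation. Convert it to its N-Boc-3-Bpin via C3 iodination, Boc protection and Miyaura borylation. Couple it directly with iodide 5 in step 5 using Pd-PEPPSI-IPent or an AntPhos-type catalyst (known for tetra-ortho-substituted biaryls), which skips steps 6–7.
2. **Step 13 (hindered Suzuki).** Oxidative addition into the di-ortho-substituted electron-rich aryl bromide may be slow, and the indolyl-Bpin may protodeboronate.
   - Fallback: switch the nucleophile class to a Negishi coupling. Make the 3-indolylzinc chloride from N-Boc-3-iodo-7-prenylindole by I/Mg exchange and transmetalation to Zn. Couple it with 10 using Pd-PEPPSI-IPent.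
3. **Step 3 (directed-metalation regiochemistry).** Lithiation could partly occur at C3, between the two OMe groups, instead of ortho to the carbamate.
   - Fallback: swap the order of steps 2 and 3. Brominate the free phenol 2 ortho to OH with NBS and i-Pr2NH in CH2Cl2 at −78 °C (ortho-selective phenol bromination). Then install the carbamate and iodinate as in step 4 to reach 5.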